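**Strategy.** Everything rests on opening ring C of the upper flavanone at O1–C8a and C4–C4a, so that ring A is delivered as 3,5-dimethoxybenzyne. The feature used is the ring A pattern itself: O1 sits on C8a, the C4 carbonyl on the neighbouring C4a, and the C5 oxygen beside C4a steers a nucleophile to C8a, while C2 is an ordinary benzylic carbinol carbon. In one operation the C2 alkoxide is O-arylated and the aryl anion acylated, which makes both bonds and ring C without touching C2. The precursor is the O-silylated methyl (3S)-3-hydroxy-3-arylpropanoate whose aryl group is ring B already bonded through C3' to C6'' of the benzyl-protected (2''S) lower flavanone.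

Key step: step 10

Remark on the chemistry: rings are lettered A (benzo), C (pyranone) and B (anisyl) in the upper flavanone and D (benzo), F (pyranone) and E (4-hydroxyphenyl) in the lower one, with doubly primed locants for the lower unit; the C3'–C6'' axis is assumed to rotate freely and is not treated as a stereo element.

**Route**

Step 1
Reactants: 1 (2S)-naringenin
Product: 2 (2S)-sakuranetin, (2S)-5-hydroxy-2-(4-hydroxyphenyl)-7-methoxychroman-4-one
Conditions: MeOH (1.1 equiv), PPh3, DIAD, THF, 0 °C → rt
Reagents that add atoms: methanol, CO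
Why: Mitsunobu etherification, in which the C7 phenol (a vinylogous acid, by far the most acidic OH) is the one engaged while the chelated C5 phenol and the ring E phenol lag behind, under neutral conditions that cannot open ring F, so C2'' stays S.

Step 2
Reactants: 2 (2S)-sakuranetin
Product: 3 (2S)-5-hydroxy-2-(4-hydroxyphenyl)-6-iodo-7-methoxychroman-4-one
Conditions: BnMe3N+ ICl2– (1.0 equiv), CaCO3, CH2Cl2–MeOH, rt
Reagents that add atoms: benzyltrimethylammonium dichloroiodate, C[N+](C)(C)Cc1ccccc1.Cl[I-]Cl
Why: Electrophilic aromatic iodination with a reagent that iodinates ortho to a free phenol, which on ring D means C6 between the C5 hydroxyl and the C7 methoxy group, one equivalent being used so that C8 and the less activated ring E are left alone in a medium too weakly basic to open ring F.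

Step 3
Reactants: 3 (2S)-5-hydroxy-2-(4-hydroxyphenyl)-6-iodo-7-methoxychroman-4-one
Product: 4 (2S)-5-(benzyloxy)-2-[4-(benzyloxy)phenyl]-6-iodo-7-methoxychroman-4-one
Conditions: KOtBu (2.0 equiv), DMF, 0 °C; then BnBr (2.4 equiv), Bu4NI (cat.), 0 °C → rt
Reagents that add atoms: benzyl bromide, BrCc1ccccc1
Why: Williamson etherification in which exactly two equivalents of base convert the two phenols into phenoxides and leave nothing stronger behind, so both oxygens are benzylated without enolising the C4'' ketone and C2'' is not scrambled through the chalcone.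

Step 4
Reactants: 5 1-(3-bromo-4-methoxyphenyl)ethanone
Product: 6 methyl 3-(3-bromo-4-methoxyphenyl)-3-oxopropanoate
Conditions: NaH (2.2 equiv), (MeO)2CO, toluene, 90 °C; then aq. HCl
Reagents that add atoms: dimethyl carbonate, COC(=O)OC
Why: Crossed Claisen condensation of the methyl ketone enolate with dimethyl carbonate, driven to completion by deprotonation of the β-keto ester formed.

Step 5
Reactants: 6 methyl 3-(3-bromo-4-methoxyphenyl)-3-oxopropanoate
Product: 7 methyl (3S)-3-(3-bromo-4-methoxyphenyl)-3-hydroxypropanoate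
Conditions: RuCl(p-cymene)[(S,S)-TsDPEN] (1 mol%), HCO2H–Et3N (5:2), DMF, 30 °C
Reagents that add atoms: none
Why: Noyori–Ikariya asymmetric transfer hydrogenation, in which the (S,S)-TsDPEN ruthenium hydride reduces the aryl ketone with the aryl ring held against the η6-arene and so gives the (S)-carbinol (the same sense as acetophenone to (S)-1-phenylethanol), which sets the future C2.

Step 6
Reactants: 7 methyl (3S)-3-(3-bromo-4-methoxyphenyl)-3-hydroxypropanoate
Product: 8 methyl (3S)-3-hydroxy-3-[4-methoxy-3-(4,4,5,5-tetramethyl-1,3,2-dioxaborolan-2-yl)phenyl]propanoate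
Conditions: B2pin2, Pd(dppf)Cl2 (3 mol%), KOAc, 1,4-dioxane, 85 °C
Reagents that add atoms: bis(pinacolato)diboron, CC1(C)OB(OC1(C)C)B1OC(C)(C)C(C)(C)O1
Why: Miyaura borylation of the aryl bromide with acetate as a base too weak to dehydrate or cleave the β-hydroxy ester, the carbinol centre taking no part.

Step 7
Reactants: 4 (2S)-5-(benzyloxy)-2-[4-(benzyloxy)phenyl]-6-iodo-7-methoxychroman-4-one; 8 methyl (3S)-3-hydroxy-3-[4-methoxy-3-(4,4,5,5-tetramethyl-1,3,2-dioxaborolan-2-yl)phenyl]propanoate
Product: 9 methyl (3S)-3-{3-[(2S)-5-(benzyloxy)-2-[4-(benzyloxy)phenyl]-7-methoxy-4-oxochroman-6-yl]-4-methoxyphenyl}-3-hydroxypropanoate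
Conditions: Pd(OAc)2 (5 mol%), SPhos (10 mol%), K3PO4 (2 equiv, aq.), THF, 40 °C
Reagents that add atoms: none
Why: Suzuki–Miyaura coupling forming the C3'–C6'' bond, the bulky electron-rich biaryl phosphine allowing the di-ortho-oxygenated iodide to couple at a temperature and basicity mild enough to spare the methyl ester, the carbinol and the C2'' centre.

Step 8
Reactants: 10 3,5-dimethoxyphenol
Product: 11 2-bromo-3,5-dimethoxyphenol
Conditions: NBS (1.0 equiv), CH2Cl2, –78 °C → rt
Reagents that add atoms: N-bromosuccinimide, O=C1CCC(=O)N1Br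
Why: Electrophilic aromatic bromination, which in a non-polar solvent at low temperature should go mainly ortho to the hydroxyl group (C2, also para to a methoxy group and less hindered than C4), any 4-bromo isomer being removed by chromatography.

Step 9
Reactants: 11 2-bromo-3,5-dimethoxyphenol
Product: 14 3,5-dimethoxy-2-(trimethylsilyl)phenyl trifluoromethanesulfonate, via aryl silyl ether 12 (not isolated), via lithium ortho-silylphenoxide 13 (not isolated)
Conditions: HMDS, 80 °C, then evaporate; n-BuLi, THF, –78 °C; Tf2O, –78 °C → rt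
Reagents that add atoms: hexamethyldisilazane, C[Si](C)(C)N[Si](C)(C)C; trifluoromethanesulfonic anhydride, O=S(=O)(OS(=O)(=O)C(F)(F)F)C(F)(F)F
Why: O-Silylation, bromine–lithium exchange and retro-Brook 1,3-shift of silicon from oxygen to the lithiated carbon give the ortho-silyl phenoxide, which triflic anhydride sulfonylates at oxygen.

Step 10
Reactants: 9 methyl (3S)-3-{3-[(2S)-5-(benzyloxy)-2-[4-(benzyloxy)phenyl]-7-methoxy-4-oxochroman-6-yl]-4-methoxyphenyl}-3-hydroxypropanoate; 14 3,5-dimethoxy-2-(trimethylsilyl)phenyl trifluoromethanesulfonate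
Product: 19 (2S)-2-{3-[(2S)-5-(benzyloxy)-2-[4-(benzyloxy)phenyl]-7-methoxy-4-oxochroman-6-yl]-4-methoxyphenyl}-5,7-dimethoxychroman-4-one, via O-silyl ether 15 (not isolated), via cesium alkoxide 16 (not isolated), via 3,5-dimethoxybenzyne 17 (not isolated), via C4a aryl anion 18 (not isolated)
Conditions: HMDS, TMSCl (cat.), CH2Cl2, rt, then evaporate; 14 (1.5 equiv, added slowly), CsF (2 equiv), 18-crown-6 (0.2 equiv), THF, 0 → 40 °C
Reagents that add atoms: none
Why: Proposed new method: fluoride, and then the methoxide released in each turnover, strips the O-silyl group from 15 and the C-silyl group from 14, so alkoxide 16 and aryne 17 arise side by side in THF with no O–H or H–F proton at hand; 16 adds to the aryne carbon that becomes C8a and the C4a aryl anion 18 attacks the ester carbonyl and expels methoxide, which ends as MeOSiMe3 instead of remaining as a base that could open either pyranone ring. The closest known reaction type is the fluoride-triggered annulation of arynes with salicylate esters to xanthones (O-arylation followed by acyl capture of the aryl anion), together with plain O-arylation of aliphatic alcohols by arynes; the alkoxide of a β-hydroxy ester has not been shown to do both. Ring C closes by 6-exo-trig acyl substitution, which forms C4–C4a after O1–C8a. No stereocentre is created, since neither bond to C2 is broken and no chalcone-type enone lies on the path, so the (S) carbinol centre set in step 5 becomes C2 unchanged. The step needs O-attack at C8a and not at C4a, which the C5 methoxy group of 17 secures by inductive polarisation and distortion of the aryne that send the nucleophile to the remote carbon and place the charge next to the methoxy group. It also needs acylation of the anion to outrun its protonation and arylation of the alkoxide to outrun retro-aldol or β-elimination, which is why the carbinol is masked as a silyl ether, 14 is kept in excess and an aprotic, non-acidic solvent replaces acetonitrile.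

Step 11
Reactants: 19 (2S)-2-{3-[(2S)-5-(benzyloxy)-2-[4-(benzyloxy)phenyl]-7-methoxy-4-oxochroman-6-yl]-4-methoxyphenyl}-5,7-dimethoxychroman-4-one
Product: 20 (2S)-5-hydroxy-2-{3-[(2S)-5-hydroxy-2-(4-hydroxyphenyl)-7-methoxy-4-oxochroman-6-yl]-4-methoxyphenyl}-7-methoxychroman-4-one (CNP0150873.1)
Conditions: BCl3 (8 equiv), C6HMe5 (6 equiv), CH2Cl2, –78 → 0 °C; MeOH, then aq. NaHCO3
Reagents that add atoms: none
Why: Lewis acid ether cleavage in which BCl3, with pentamethylbenzene as benzyl cation scavenger, removes both aryl benzyl ethers at low temperature and, through chelation to the C4 carbonyl, only the peri C5 methyl ether among the four methoxy groups, no bond to C2 or C2'' being involved.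

**Compound list**

1 | (2S)-naringenin, (2S)-5,7-dihydroxy-2-(4-hydroxyphenyl)chroman-4-one | O=C1C[C@@H](c2ccc(O)cc2)Oc2cc(O)cc(O)c21 | starting material
2 | (2S)-sakuranetin, (2S)-5-hydroxy-2-(4-hydroxyphenyl)-7-methoxychroman-4-one | O=C1C[C@@H](c2ccc(O)cc2)Oc2cc(OC)cc(O)c21 | intermediate
3 | (2S)-5-hydroxy-2-(4-hydroxyphenyl)-6-iodo-7-methoxychroman-4-one | O=C1C[C@@H](c2ccc(O)cc2)Oc2cc(OC)c(I)c(O)c21 | intermediate
4 | (2S)-5-(benzyloxy)-2-[4-(benzyloxy)phenyl]-6-iodo-7-methoxychroman-4-one | O=C1C[C@@H](c2ccc(OCc3ccccc3)cc2)Oc2cc(OC)c(I)c(OCc3ccccc3)c21 | intermediate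
5 | 1-(3-bromo-4-methoxyphenyl)ethanone | CC(=O)c1ccc(OC)c(Br)c1 | starting material
6 | methyl 3-(3-bromo-4-methoxyphenyl)-3-oxopropanoate | COC(=O)CC(=O)c1ccc(OC)c(Br)c1 | intermediate
7 | methyl (3S)-3-(3-bromo-4-methoxyphenyl)-3-hydroxypropanoate | O[C@H](c1ccc(OC)c(Br)c1)CC(=O)OC | intermediate
8 | methyl (3S)-3-hydroxy-3-[4-methoxy-3-(4,4,5,5-tetramethyl-1,3,2-dioxaborolan-2-yl)phenyl]propanoate | O[C@H](c1ccc(OC)c(B2OC(C)(C)C(C)(C)O2)c1)CC(=O)OC | intermediate
9 | methyl (3S)-3-{3-[(2S)-5-(benzyloxy)-2-[4-(benzyloxy)phenyl]-7-methoxy-4-oxochroman-6-yl]-4-methoxyphenyl}-3-hydroxypropanoate | O[C@H](c1ccc(OC)c(-c3c(OC)cc4c(c3OCc5ccccc5)C(=O)C[C@@H](c3ccc(OCc5ccccc5)cc3)O4)c1)CC(=O)OC | intermediate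
10 | 3,5-dimethoxyphenol | COc1cc(O)cc(OC)c1 | starting material
11 | 2-bromo-3,5-dimethoxyphenol | COc1cc(O)c(Br)c(OC)c1 | intermediate
12 | (2-bromo-3,5-dimethoxyphenoxy)trimethylsilane (not isolated) | COc1cc(O[Si](C)(C)C)c(Br)c(OC)c1 | intermediate
13 | lithium 3,5-dimethoxy-2-(trimethylsilyl)phenoxide (not isolated) | [Li+].COc1cc([O-])c([Si](C)(C)C)c(OC)c1 | intermediate
14 | 3,5-dimethoxy-2-(trimethylsilyl)phenyl trifluoromethanesulfonate | COc1cc(OC)c([Si](C)(C)C)c(OS(=O)(=O)C(F)(F)F)c1 | intermediate
15 | methyl (3S)-3-{3-[(2S)-5-(benzyloxy)-2-[4-(benzyloxy)phenyl]-7-methoxy-4-oxochroman-6-yl]-4-methoxyphenyl}-3-(trimethylsilyloxy)propanoate (not isolated) | C[Si](C)(C)O[C@H](c1ccc(OC)c(-c3c(OC)cc4c(c3OCc5ccccc5)C(=O)C[C@@H](c3ccc(OCc5ccccc5)cc3)O4)c1)CC(=O)OC | intermediate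
16 | cesium (1S)-alkoxide of 9 (not isolated) | [Cs+].[O-][C@H](c1ccc(OC)c(-c3c(OC)cc4c(c3OCc5ccccc5)C(=O)C[C@@H](c3ccc(OCc5ccccc5)cc3)O4)c1)CC(=O)OC | intermediate
17 | 3,5-dimethoxybenzyne, 1,2-didehydro-3,5-dimethoxybenzene (not isolated) | COC1=CC(OC)=CC#C1 | intermediate
18 | cesium 2-{(1S)-aryl(2-methoxycarbonylethyl)oxy}-4,6-dimethoxyphenyl anion, the O-arylated C4a carbanion (not isolated) | [Cs+].COc1cc(OC)[c-]c(O[C@H](c2ccc(OC)c(-c3c(OC)cc4c(c3OCc5ccccc5)C(=O)C[C@@H](c3ccc(OCc5ccccc5)cc3)O4)c2)CC(=O)OC)c1 | intermediate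
19 | (2S)-2-{3-[(2S)-5-(benzyloxy)-2-[4-(benzyloxy)phenyl]-7-methoxy-4-oxochroman-6-yl]-4-methoxyphenyl}-5,7-dimethoxychroman-4-one | COc1cc(OC)c2c(c1)O[C@H](c1ccc(OC)c(-c3c(OC)cc4c(c3OCc5ccccc5)C(=O)C[C@@H](c3ccc(OCc5ccccc5)cc3)O4)c1)CC2=O | intermediate
20 | (2S)-5-hydroxy-2-{3-[(2S)-5-hydroxy-2-(4-hydroxyphenyl)-7-methoxy-4-oxochroman-6-yl]-4-methoxyphenyl}-7-methoxychroman-4-one | COc1cc(O)c2c(c1)O[C@H](c1ccc(OC)c(-c3c(OC)cc4c(c3O)C(=O)C[C@@H](c3ccc(O)cc3)O4)c1)CC2=O | target

**Step count**

Total: 11 steps. Longest linear sequence: 6 steps (1, 2, 3, 7, 10, 11 from naringenin; equally 4, 5, 6, 7, 10, 11 from the acetophenone).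

**Steps most likely to fail**

Step 10 (proposed new method). The C4a anion may be protonated, or may take the C3 hydrogen of its own ester, before it is acylated; this would leave an open 3-aryloxy ester or, after β-elimination, a cinnamate. The alkoxide may also fragment by retro-aldol, or transient alkoxide base may open ring F through the chalcone and erode C2''. The fallback uses known chemistry, a catalyst-controlled Hayashi–Miyaura conjugate arylation of a chromone, and sets out from iodide 4. Suzuki–Miyaura coupling of 4 with commercial (5-chloro-2-methoxyphenyl)boronic acid (Pd(dppf)Cl2, K3PO4, THF–H2O, 50 °C, the C–Cl bond being left alone) should give (2S)-5-(benzyloxy)-2-[4-(benzyloxy)phenyl]-6-(5-chloro-2-methoxyphenyl)-7-methoxychroman-4-one F1. Borylation of the aryl chloride with B2(OH)4 (Pd(OAc)2, XPhos, KOAc, EtOH, 80 °C) should give {3-[(2S)-5-(benzyloxy)-2-[4-(benzyloxy)phenyl]-7-methoxy-4-oxochroman-6-yl]-4-methoxyphenyl}boronic acid F2. The acceptor is made from commercial 1-(2-hydroxy-4,6-dimethoxyphenyl)ethanone, which on heating with DMF dimethyl acetal gives (E)-3-(dimethylamino)-1-(2-hydroxy-4,6-dimethoxyphenyl)prop-2-en-1-one F3 and on treatment with HCl in CH2Cl2 cyclises to 5,7-dimethoxy-4H-chromen-4-one F4. Rhodium-catalysed asymmetric 1,4-addition of F2 to F4 ([RhOH(cod)]2 with an electron-poor atropisomeric bisphosphine of the MeO-F12-BIPHEP type, the antipode chosen for the 2S face, aqueous toluene, 20–40 °C, no added base) should give 19, where the route is rejoined. C2'' is a spectator and C2 is set by the ligand.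

Step 7. Transmetalation onto the di-ortho-oxygenated arylpalladium species may be slow. Protodeboronation of the electron-rich ortho-methoxy boronate, saponification of the methyl ester, or base-induced opening of ring F with loss of C2'' configuration could then compete. The fallback is a base-free Stille coupling and sets out from bromide 7. Stannylation with hexamethylditin (Pd(PPh3)4, toluene, 100 °C) should give methyl (3S)-3-hydroxy-3-[4-methoxy-3-(trimethylstannyl)phenyl]propanoate F5. Coupling of F5 with iodide 4 under neutral conditions (Pd(PPh3)4, CuI, DMF, 50 °C) should give 9, where the route is rejoined.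

Step 11. Cleavage of the hindered 5''-O-benzyl group or of the C5 methyl ether may stay incomplete. Benzyl cations may escape the scavenger and alkylate the electron-rich rings A and D. The Lewis acid may also ionise the p-methoxybenzylic C2–O1 bond and erode C2. The fallback separates the two tasks and sets out from 19. Hydrogenolysis (H2, Pd/C, EtOAc–THF, rt) should remove both benzyl groups and give (2S)-2-{3-[(2S)-5-hydroxy-2-(4-hydroxyphenyl)-7-methoxy-4-oxochroman-6-yl]-4-methoxyphenyl}-5,7-dimethoxychroman-4-one F6. Chelation-controlled demethylation of the peri C5 methyl ether of F6 with MgI2 etherate (THF–toluene, 60 °C) should then give the target 20.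

**Further compounds**

F1 | step 10 | (2S)-5-(benzyloxy)-2-[4-(benzyloxy)phenyl]-6-(5-chloro-2-methoxyphenyl)-7-methoxychroman-4-one | O=C1C[C@@H](c2ccc(OCc3ccccc3)cc2)Oc2cc(OC)c(-c3cc(Cl)ccc3OC)c(OCc3ccccc3)c21
F2 | step 10 | {3-[(2S)-5-(benzyloxy)-2-[4-(benzyloxy)phenyl]-7-methoxy-4-oxochroman-6-yl]-4-methoxyphenyl}boronic acid | O=C1C[C@@H](c2ccc(OCc3ccccc3)cc2)Oc2cc(OC)c(-c3cc(B(O)O)ccc3OC)c(OCc3ccccc3)c21
F3 | step 10 | (E)-3-(dimethylamino)-1-(2-hydroxy-4,6-dimethoxyphenyl)prop-2-en-1-one | CN(C)/C=C/C(=O)c1c(O)cc(OC)cc1OC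
F4 | step 10 | 5,7-dimethoxy-4H-chromen-4-one | O=c1ccoc2cc(OC)cc(OC)c12
F5 | step 7 | methyl (3S)-3-hydroxy-3-[4-methoxy-3-(trimethylstannyl)phenyl]propanoate | O[C@H](c1ccc(OC)c([Sn](C)(C)C)c1)CC(=O)OC
F6 | step 11 | (2S)-2-{3-[(2S)-5-hydroxy-2-(4-hydroxyphenyl)-7-methoxy-4-oxochroman-6-yl]-4-methoxyphenyl}-5,7-dimethoxychroman-4-one | COc1cc(OC)c2c(c1)O[C@H](c1ccc(OC)c(-c3c(OC)cc4c(c3O)C(=O)C[C@@H](c3ccc(O)cc3)O4)c1)CC2=O
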